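I began with an easy step: I multiplied each target percent by the substrate charge of its run, which gave c(target) as a concentration.

| flask | substrate | partner | free catalyst | temperature | remark | time |
|---|---|---|---|---|---|---|
| midnight | 0.40 M | 0.48 M | 10 mM | 35 °C | run made earlier |  |
| dusk | 0.27 M | 0.48 M | 10 mM | 50 °C | run made earlier |  |
| summer | 0.60 M | 0.48 M | 10 mM | 35 °C | run made earlier |  |
| south-west | 0.40 M (fed, over 50 h) | 0.480 M | 10 mM | 50 °C | all else is in the flask from the start; the feed brings no volume worth counting | 2.5 d |
| north | 0.40 M | 0.480 M (fed, over 50 h) | 10 mM | 50 °C | all else is in the flask from the start; the feed brings no volume worth counting | 2.5 d |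
| south | 0.40 M | 0.480 M | 10 mM |  | everything together at the start at 30 °C, warmed to 50 °C at 50 h | 2.5 d |
| north-west | 0.40 M | 0.480 M (in portions, 3, over 50 h) | 10 mM | 50 °C | first portion at the start, last at 50 h | 2.5 d |
| east | 0.40 M | 0.480 M (fed, over 50 h) | 10 mM |  | the addition at 30 °C, then warmed to 50 °C; the feed brings no volume worth counting | 2.5 d |

| run | time / d | target / % | substrate / % |
|---|---|---|---|
| midnight | 0.833 | 14.7 | 82.4 |
| midnight | 1.67 | 22.8 | 75.7 |
| midnight | 2.00 | 24.0 | 72.5 |
| midnight | 4.00 | 32.8 | 64.9 |
| dusk | 0.333 | 15.4 | 80.5 |
| dusk | 0.833 | 21.5 | 74.0 |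
| dusk | 1.67 | 26.0 | 70.1 |
| dusk | 2.50 | 27.5 | 69.9 |
| summer | 0.417 | 5.2 | 92.6 |
| summer | 1.04 | 11.2 | 86.2 |
| summer | 2.00 | 16.8 | 81.9 |
| summer | 5.00 | 23.3 | 74.8 |

(each reading ± 0.5 percentage points)

- what was read earlier has a scatter of 0.5 percentage points, one standard deviation

- the flask with the highest amount of target, in percent of the substrate charged ("all alike" if they lie within 1.5 percentage points) (south-west / north / south / north-west / east / all alike)
- final target, as a percentage of the substrate charged, in south-west
- final target, as a percentage of the substrate charged, in north
- final target, as a percentage of the substrate charged, in south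
- final target, as a percentage of the substrate charged, in north-west
- final target, as a percentage of the substrate charged, in east

Next I plotted time over c(target) against time. The points lay close to a straight line, so the rate faded in a regular way. The inverse slope gives the concentration of target that the line approaches.

The midnight run, from its first and last readings, gave 0.194 M. The summer run, with more substrate at the same temperature, gave 0.205 M. These two runs started from different substrate charges, yet they agreed, so I trusted the line.

At 50 °C there were again two ways to the number. The last dusk reading gave 0.0743 M, but the line gave 0.0844 M, which is higher. I called this line value the ceiling: the c(target) that the dusk line approaches for this catalyst charge at that temperature, with substrate and partner in from the start. Per catalyst charged, it is a turnover number of 8.44.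

One of the two had to cheat. The line also gave a half-ceiling time of 0.343 d. From the first and last dusk readings it put the third dusk reading at 25.9 %, and I had read 26.0 %. Taken as a ceiling, the last dusk reading was the cheat, since the readings were still climbing from 26.0 % to 27.5 %.

On a charge of 0.40 M, the ceiling is 21.1 %. By 2.5 d the line reaches 18.6 %, and that was my mark for south-west. The midnight line, at 35 °C, stood 2.30 times above the dusk line, so I put south, which starts cold, first. Partner was never varied, so I gave north, north-west and east no number.

The forecast named south, with south-west at 17 %, below my mark, north at 6 %, south at 29.5 %, north-west at 8 % and east at 16 %: “Cool running therefore wins, and south comes out highest.”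

The flasks gave 22.7 % in south-west, 3.49 % in north, 28.1 % in south, 6.43 % in north-west and 8.31 % in east, so south led.

    substrate + free catalyst ⇌ catalyst intermediate A (K = 4.82 L mol⁻¹, k = 0.127 L mol⁻¹ s⁻¹, Ea = 50.0 kJ mol⁻¹, ΔH = −48.0 kJ mol⁻¹)
    partner + catalyst intermediate A ⇌ catalyst intermediate B (K = 2.80 L mol⁻¹, k = 0.0112 L mol⁻¹ s⁻¹, Ea = 64.0 kJ mol⁻¹, ΔH = −84.0 kJ mol⁻¹)
    catalyst intermediate B ⇌ free catalyst + target (K = 5.80 M, k = 0.00113 s⁻¹, Ea = 102 kJ mol⁻¹, ΔH = −34.0 kJ mol⁻¹)
    2 catalyst intermediate A → spent catalyst (k = 0.0611 L mol⁻¹ s⁻¹, Ea = 67.0 kJ mol⁻¹)
    partner → decomposed reagent (k = 3.34 × 10⁻⁶ s⁻¹, Ea = 114 kJ mol⁻¹)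
    (constants at 50 °C)

South held 0.112 M of target, over the ceiling of 0.0844 M, and it had spent its first 50 h cold. South-west held 0.0908 M, just above that ceiling. North, with its partner fed slowly, held 0.0140 M, so there the ceiling stood 6.05 times above the target. The main reason for the low target in north was the pairing of catalyst intermediate A into spent catalyst. With that step struck out, north reached 67.7 % instead of 3.49 %.

The earlier runs and the new flask are simulated for substances that don't exist.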